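## Structural features

The target is a C20 acid with two carbocycles, one lactone ring and one ether bridge. Ring A is a cyclohexanone (C13, C14, C15, C16, C20, C19) whose C16 and C19 are tied by O17–C18 into an 8,8-dimethyl-6-oxabicyclo[3.2.1]octan-3-one; ring B is a δ-lactone (C10, O11, C12, C13, C7, C8); ring C is a cyclohexane (C4 to C9) carrying the (R)-propanoic acid chain (C1 to C3) on C4. Rings A and B meet only at the spiro carbon C13, and rings B and C are cis-fused through C7–C8. There are seven stereocentres: C2 outside the rings, C4, C7 and C8 on ring C, the quaternary C13, and the bridgeheads C16 and C19. C19, C13, C7 and C8 are contiguous, and C13 carries C7 on the face of the C20 bridge (exo) and C12 on the face of the O17–C18 bridge (endo). Fragile points are the C14 ketone (a β-alkoxy ketone through C16–O17, open to retro-oxa-Michael cleavage, with two different α-carbons C13 and C15), the lactone with its epimerisable C8–H, and C2–H α to the acid. The real difficulty is the spiro centre C13: its two carbon substituents differ only in the ring face they occupy, and its configuration must be relayed to C7 and C8 and matched with the remote C4 and C2. The key step exploits the fact that C8 and C7 are α and β to the lactone carbonyl C10, so ring C can be annulated onto a C7=C8 unsaturated spiro lactone in which C13 (flat C14 carbonyl on one side, branched C19 on the other) is the only stereocentre near the reacting bond.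

## Logic of the disconnections

32 to 29: no skeletal bond is cut; the C3 carboxyl is traced through 31 and 30 to the C3–O benzyl ether of 29. As an ester, C2 would be α to a carbonyl and, in 23, also allylic, so it would not hold its configuration; as CH2OBn it is inert. The gain is that C2 comes unchanged from 17. The demand is a debenzylation and an oxidation at the end that neither epimerise C2 (through 31) nor open the β-alkoxy ketone.

29 to 26: the C5 methylene is traced through 28 and 27 to the C5 carbonyl of 26. That carbonyl is what the diene oxygen leaves behind, and it makes C4–H exchangeable, so C4 is set by equilibration and not by a kinetic event. The demand is a deoxygenation that distinguishes the C5 carbonyl from the C14 carbonyl; this relies on the hindrance of C14 between quaternary C13 and the bridge.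

26 to 16 and 23: cutting C6–C7 and C8–C9 of 24 (the enol ether of 25 and 26) removes ring C and two stereocentres and divides the molecule into 16 (rings A and B, three stereocentres) and 23 (C1 to C6 and C9, one stereocentre). C7=C8 of 16 is activated by C10, and the oxygen on C5 of 23 polarises the diene so that C6 bonds to C7. The gain is convergence and a ring fusion that is cis by necessity. The demand is reaction at a β-carbon attached to quaternary C13, on the face of C7=C8 flanked by C14 and not by C19.

16 to 12 and 13: cutting O11–C10 and C7=C8 (through 15 and 14) reduces ring B to two one-carbon groups on C13, C7 as an aldehyde and C12 as a silyloxymethyl group. A (Z)-selective olefination followed by lactonisation is a dependable entry to 5,6-dihydropyran-2-ones. The demand is Z selectivity at a neopentyl aldehyde, and that C7 and C12, which differ only in the face of ring A they occupy, are kept distinct by different oxygen protecting groups.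

12 to 7: cutting O17–C16 (through 11, 10, 9 and 8) opens the bridge to a monocyclic C15=C16 enone with C18 as the vinyl carbon of 7. Keeping C15=C16 until C13 is fully substituted means C15 can never be enolised. This removes the C13/C15 regiochemical problem of a preformed bicyclic ketone and keeps the β-alkoxy ketone out of every strong-base step. The gain is that C16 follows from C19. The demand is that only one Michael acceptor and one free hydroxyl are present at ring closure, so C7 is held as an acetate and the enoate is built afterwards.

7 to 3: cutting C13–C7 and then C13–C12 (through 6, 5 and 4) gives two aldol bonds to formaldehyde. C13 is the only enolisable position of 3 and of 5. Both carbons enter at the alcohol oxidation level, which avoids a formyl/hydroxymethyl 1,3-dicarbonyl at C13 that would lose its formyl group. The demand is that the second electrophile enters trans to the C19 substituent; because the target has C7 trans and C12 cis to C18, C12 must come first and C7 second.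

3 to 1: cutting C19–C18 leads to the achiral dienone 2, made from 1 by dehydrogenation; the vinyl group is a masked hydroxymethyl. Because 2 is symmetric, one catalytic enantioselective conjugate addition sets C19, from which C13, C16 and later C7, C8 and C4 follow. The demand is enantioselective addition to a neopentyl β-carbon that stops after one addition.

23 to 17: cutting C4=C9 and C4–C5 (through 22, 21, 20, 19 and 18) makes the ester carbon of 17 into C4 and its CH2OH into C3. An acyl-anion equivalent brings C5 and C6, and a methylenation brings C9. The gain is C2 from the chiral pool. The demand is that no basic reagent meets 20, a β-benzyloxy ketone with an α-stereocentre.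

## Other disconnections considered

Alternative 1: The cut is C18–C19, so the ether bridge is the last ring closed. The precursor A1 is a ring A cyclohexenone (C13=C19) that already carries ring C on C13 and an oxyacetic acid on the C16 oxygen. Photocatalytic oxidative decarboxylation of A1 would give the C18 α-alkoxymethyl radical, which would add 5-exo-trig to C19; reduction and protonation at C13 would give the bridged ketone A2.
- In favour: the conditions are mild and neutral, the tether allows only a cis bridge, and the β-alkoxy ketone appears only at the end. On that last point it is better than the chosen plan, which carries this group from 10 to 32.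
- Against: A2 still has hydrogen on C13, so C12 and the lactone must be added by hydroxymethylation of a ketone that can enolise towards C13 or C15. This is the regiochemical problem the chosen plan avoids. A1 also needs a C7–C13 bond between a stereochemically complete ring C and a hindered enone α-carbon, with no rigid element relaying configuration between the rings.
- Comparison: the chosen plan builds the quaternary centre early on a small ring and lets it direct C7 and C8; Alternative 1 builds it last. A radical conjugate addition tolerates functional groups at least as well as a Lewis-acid cycloaddition (equal or better). In step economy Alternative 1 is linear and should be longer, because ring C and its stereocentres must be complete before ring A is finished.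

Alternative 2: The cut is C19–C20 inside ring A, leading back to the acyclic epoxide A4 of commercial geranyl acetate A3. A Lewis acid such as ZrCl4, or Cp2TiCl (trivalent titanium) in a radical variant, would open the epoxide at C20; C19 of the C13=C19 alkene would attack, and loss of a hydrogen from C12 would give A5 with an exocyclic C13=C12 alkene.
- In favour: A3 is very cheap, A4 is accessible enantioenriched by established asymmetric oxidation chemistry, and two or three steps give a ring A with the C20 methyl groups, the C16 oxygen and C18 in the correct cis relationship and C12 already attached. As a source of enantioenriched ring A it is shorter than steps 1 to 6 and on that count the better of the two.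
- Against: cationic closures of this kind tend to give alkene isomer mixtures. C14 is not oxidised in A5, and the bridge needs a separate substitution between O17 and C18. Above all, C13 is left sp2: turning C13=C12 into a quaternary carbon bearing C12–O and C7 is not simpler than the double aldol of steps 3 and 4.
- Comparison: Alternative 2 answers only ring A and would still need the chosen cycloaddition or an equivalent for ring C. Its stereochemistry comes from one epoxide stereocentre, equal in principle to the single catalyst-controlled step 2. Overall it should be longer because of the oxidation-state adjustments at C12, C13 and C14.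

Alternative 3: The cut is C15–C16, leading back to the tetrahydrofuran A6, a C16 methyl acetal whose C19 carries a 2-(trimethylsilylmethyl)allyl chain (C13, C14, C15). BF3·OEt2 would ionise the acetal to the C16 oxocarbenium ion; the allylsilane would attack through its terminal carbon C15 and close the six-membered carbocycle across the five-membered ether, leaving an exocyclic methylene on C14 in A7. Ozonolysis would then give the ring A ketone.
- In favour: the bridge can only be cis, the single stereocentre C19 controls C16, and the C–C bond formation is irreversible, so it does not depend on an oxa-Michael equilibrium. On that point it is the equal or the better of step 6.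
- Against: A7 and its derived ketone have two unsubstituted α-carbons (C13 and C15) with nothing to distinguish them. The spiro centre would have to be built on the bicyclic ketone, with a regiochemical problem and under enolising conditions that can open the β-alkoxy ketone. Enantioenriched A6 is itself several steps from commercial material.
- Comparison: the chosen plan makes C13 quaternary before the bridge exists. Both closures form a small ring with enforced cis geometry (equal). Alternative 3 needs more steps to reach 16, because the functionalisation of C13 comes on top of the synthesis of A6.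

Key step: step 16

Remarks on the chemistry:
- Atom numbers C1 to C20 (O11, O17) follow the target skeleton and are kept for every intermediate. "Exo" means the face of the C20 bridge and "endo" the face of the O17–C18 bridge.
- Compounds 16, 23 and 24 agree with the target at every stereocentre, so no structure needs correction. Compound 17 is (S) and 23 is (R) only because the CIP ranking at C2 changes.
- Assumption: (R)-BINAP in step 2 is assigned by analogy with the sense of addition to cyclohex-2-en-1-one; the other ligand enantiomer is used if the analogy does not hold.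

## Steps

Step 1
Reactants: 1 4,4-dimethylcyclohex-2-en-1-one
Product: 2 4,4-dimethylcyclohexa-2,5-dien-1-one
Conditions: DDQ, 1,4-dioxane, reflux
Reagents that add atoms: none
Why: DDQ dehydrogenation of a cyclohexenone whose γ-carbon (C20) is quaternary can only give the cross-conjugated dienone, since aromatisation is blocked. The achiral product has two homotopic enone units, one of which later blocks C15 and serves as the oxa-Michael acceptor.

Step 2
Reactants: 2 4,4-dimethylcyclohexa-2,5-dien-1-one
Product: 3 (R)-5-ethenyl-4,4-dimethylcyclohex-2-en-1-one
Conditions: CH2=CHBF3K (0.8 equiv), [Rh(cod)2]BF4 (3 mol%), (R)-BINAP (3.3 mol%), toluene/H2O (4:1), 100 °C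
Reagents that add atoms: potassium vinyltrifluoroborate, C=C[B-](F)(F)F.[K+]
Why: Rhodium-catalysed asymmetric 1,4-addition of an alkenylboron reagent (Hayashi–Miyaura type) to one of the two homotopic enone units desymmetrises 2 and sets C19 under ligand control. The dienone is kept in excess to suppress a second addition, and the vinyl group is a masked C18 hydroxymethyl that is inert to the enolate chemistry that follows.

Step 3
Reactants: 3 (R)-5-ethenyl-4,4-dimethylcyclohex-2-en-1-one
Product: 5 (5S,6R)-5-ethenyl-4,4-dimethyl-6-[(triisopropylsilyloxy)methyl]cyclohex-2-en-1-one, via aldol 4 (not isolated)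
Conditions: LiN(i-Pr)2, THF, −78 °C; CH2O (THF solution from cracked paraformaldehyde); i-Pr3SiOTf, −78 → −30 °C
Reagents that add atoms: formaldehyde, C=O; triisopropylsilyl trifluoromethanesulfonate, CC(C)[Si](C(C)C)(C(C)C)OS(=O)(=O)C(F)(F)F
Why: Kinetic α′-deprotonation of the enone can occur only at C13 (C15 is vinylic, C20 quaternary); aldol addition to formaldehyde brings in C12, and silylation of the lithium aldolate in situ prevents dehydration. The triisopropylsilyl group is chosen because it resists migration to a neighbouring hydroxyl; the C13 configuration formed here (trans expected) is erased in step 4.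

Step 4
Reactants: 5 (5S,6R)-5-ethenyl-4,4-dimethyl-6-[(triisopropylsilyloxy)methyl]cyclohex-2-en-1-one
Product: 7 [6-ethenyl-5,5-dimethyl-2-oxo-1-[(triisopropylsilyloxy)methyl]cyclohex-3-en-1-yl]methyl acetate (CH2OAc trans to ethenyl), via aldol 6 (not isolated)
Conditions: LiN(i-Pr)2, THF, −78 °C; CH2O (THF solution); Ac2O, −78 → 0 °C
Reagents that add atoms: formaldehyde, C=O; acetic anhydride, CC(=O)OC(C)=O
Why: C13–H is again the only acidic position, and the tetrasubstituted enolate should be attacked by formaldehyde anti to the neighbouring vinyl group, which allylic 1,2-strain holds pseudoaxial on C19; the new carbon C7 therefore ends trans to C18 and C12 cis, as in the target. Acetylation in situ masks the C7 hydroxyl so that only the C18 hydroxyl can later add to C16, and the quaternary β-acetoxy ketone has no α-hydrogen and cannot eliminate.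

Step 5
Reactants: 7 [6-ethenyl-5,5-dimethyl-2-oxo-1-[(triisopropylsilyloxy)methyl]cyclohex-3-en-1-yl]methyl acetate
Product: 8 [6-formyl-5,5-dimethyl-2-oxo-1-[(triisopropylsilyloxy)methyl]cyclohex-3-en-1-yl]methyl acetate
Conditions: OsO4 (2 mol%), NaIO4, 2,6-lutidine, dioxane/H2O, rt
Reagents that add atoms: sodium periodate, [Na+].[O-]I(=O)(=O)=O
Why: Lemieux–Johnson cleavage: OsO4 dihydroxylates the electron-rich monosubstituted vinyl group much faster than the electron-poor enone double bond, and periodate cleaves the diol to the C18 aldehyde. Lutidine buffers the medium against epimerisation of C19.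

Step 6
Reactants: 8 [6-formyl-5,5-dimethyl-2-oxo-1-[(triisopropylsilyloxy)methyl]cyclohex-3-en-1-yl]methyl acetate
Product: 11 2-(hydroxymethyl)-8,8-dimethyl-2-[(triisopropylsilyloxy)methyl]-6-oxabicyclo[3.2.1]octan-3-one (CH2OH exo; CH2OSi endo), via hydroxy enone 9 (not isolated), via bicyclic acetate 10 (not isolated)
Conditions: NaBH4, MeOH/CH2Cl2, −78 °C; acetone; K2CO3 (cat.), MeOH, 0 °C → rt
Reagents that add atoms: none
Why: At −78 °C the aldehyde should be reduced far faster than the hindered cross-conjugated ketone; base then triggers 5-exo-trig oxa-Michael addition of the C18 alkoxide to C16, the only acceptor present. This can give only the cis-bridged 6-oxabicyclo[3.2.1]octan-3-one, so C16 follows from C19; methanolysis of the acetate frees the C7 hydroxyl only after C16 is consumed.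

Step 7
Reactants: 11 2-(hydroxymethyl)-8,8-dimethyl-2-[(triisopropylsilyloxy)methyl]-6-oxabicyclo[3.2.1]octan-3-one
Product: 12 8,8-dimethyl-3-oxo-2-[(triisopropylsilyloxy)methyl]-6-oxabicyclo[3.2.1]octane-2-carbaldehyde (CHO exo)
Conditions: Dess–Martin periodinane, CH2Cl2, 0 °C → rt
Reagents that add atoms: none
Why: Dess–Martin oxidation of the neopentyl primary alcohol gives a non-enolisable β-keto aldehyde. No base is present that could open the β-alkoxy ketone or cause retro-Claisen loss of the formyl group.

Step 8
Reactants: 12 8,8-dimethyl-3-oxo-2-[(triisopropylsilyloxy)methyl]-6-oxabicyclo[3.2.1]octane-2-carbaldehyde; 13 methyl bis(2,2,2-trifluoroethyl)phosphonoacetate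
Product: 14 methyl (Z)-3-[8,8-dimethyl-3-oxo-2-[(triisopropylsilyloxy)methyl]-6-oxabicyclo[3.2.1]octan-2-yl]prop-2-enoate (alkenyl exo)
Conditions: KN(SiMe3)2, 18-crown-6, THF, −78 °C
Reagents that add atoms: none
Why: Still–Gennari variant of the Horner–Wadsworth–Emmons reaction: the electron-poor phosphonate eliminates quickly from the kinetic adduct under dissociating conditions and should give the (Z)-enoate needed for ring closure. The aldehyde reacts in preference to the hindered ketone, and the preformed phosphonate anion is too weak a base to enolise C15.

Step 9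
Reactants: 14 methyl (Z)-3-[8,8-dimethyl-3-oxo-2-[(triisopropylsilyloxy)methyl]-6-oxabicyclo[3.2.1]octan-2-yl]prop-2-enoate
Product: 16 8,8-dimethyl-2′H-spiro[6-oxabicyclo[3.2.1]octane-2,3′-pyran]-3,6′-dione (spiro 5,6-dihydropyran-2-one; C13 S; C16 R; C19 R), via hydroxy ester 15 (not isolated)
Conditions: HF·pyridine, THF/pyridine, 0 °C → rt; PPTS (cat.), benzene, 50 °C
Reagents that add atoms: none
Why: Desilylation frees the C12 hydroxyl, which is held next to the ester across the (Z)-alkene and lactonises by transesterification to the 5,6-dihydropyran-2-one. The mildly acidic medium leaves the β-alkoxy ketone closed.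

Step 10
Reactants: 17 methyl (S)-3-hydroxy-2-methylpropanoate
Product: 18 methyl (S)-3-(benzyloxy)-2-methylpropanoate
Conditions: BnOC(=NH)CCl3, TfOH (cat.), CH2Cl2/cyclohexane, 0 °C → rt
Reagents that add atoms: benzyl 2,2,2-trichloroacetimidate, N=C(OCc1ccccc1)C(Cl)(Cl)Cl
Why: Acid-catalysed benzylation with the trichloroacetimidate avoids the basic conditions that would epimerise C2 or cause β-elimination of the hydroxy ester.

Step 11
Reactants: 18 methyl (S)-3-(benzyloxy)-2-methylpropanoate
Product: 19 (S)-3-(benzyloxy)-N-methoxy-N,2-dimethylpropanamide
Conditions: MeNH(OMe)·HCl, i-PrMgCl, THF, −20 °C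
Reagents that add atoms: N,O-dimethylhydroxylamine hydrochloride, CNOC.Cl
Why: Direct aminolysis of the ester by the magnesium amide gives the Weinreb amide without epimerising C2. The amide ensures that the organolithium of the next step adds only once.

Step 12
Reactants: 19 (S)-3-(benzyloxy)-N-methoxy-N,2-dimethylpropanamide
Product: 20 (S)-5-(benzyloxy)-2-ethoxy-4-methylpent-1-en-3-one
Conditions: CH2=C(OEt)Li (from ethyl vinyl ether, t-BuLi, THF, −78 → 0 °C), THF, −78 °C; aq. NH4Cl
Reagents that add atoms: ethyl vinyl ether, C=COCC
Why: The acyl-anion equivalent 1-ethoxyvinyllithium adds to the Weinreb amide, and the chelated tetrahedral intermediate collapses only on work-up. This forms C4–C5 with C5 already at the enol ether oxidation level.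

Step 13
Reactants: 20 (S)-5-(benzyloxy)-2-ethoxy-4-methylpent-1-en-3-one
Product: 21 (R)-{[(4-ethoxy-2-methyl-3-methylidenepent-4-en-1-yl)oxy]methyl}benzene
Conditions: Cp2TiMe2, toluene, 65 °C, dark
Reagents that add atoms: dimethyltitanocene, C[Ti](C)(C1C=CC=C1)C1C=CC=C1
Why: Petasis methylenation is not basic, so the C4 carbonyl becomes C4=C9 without enolising the α-stereocentre C2 or eliminating the β-benzyloxy group, as a phosphorus ylide might. The descriptor changes from S to R only because the CIP ranking at C2 changes.

Step 14
Reactants: 21 (R)-{[(4-ethoxy-2-methyl-3-methylidenepent-4-en-1-yl)oxy]methyl}benzene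
Product: 22 (R)-5-(benzyloxy)-4-methyl-3-methylidenepentan-2-one
Conditions: 0.5 M HCl, THF, 0 °C
Reagents that add atoms: water, O
Why: Protonation of the enol ether at its terminal carbon C6 and hydrolysis of the oxocarbenium ion liberate the α-methylene methyl ketone. C2 is not α to the carbonyl and is not at risk.

Step 15
Reactants: 22 (R)-5-(benzyloxy)-4-methyl-3-methylidenepentan-2-one
Product: 23 2-(tert-butyldimethylsilyloxy)-3-[(R)-1-(benzyloxy)propan-2-yl]buta-1,3-diene
Conditions: TBSOTf, Et3N, CH2Cl2, 0 °C
Reagents that add atoms: tert-butyldimethylsilyl trifluoromethanesulfonate, CC(C)(C)[Si](C)(C)OS(=O)(=O)C(F)(F)F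
Why: Soft enolisation can occur only towards the methyl group C6, because C4 carries no hydrogen. The 2-silyloxy-1,3-diene is therefore formed regiospecifically.

Step 16
Reactants: 16 8,8-dimethyl-2′H-spiro[6-oxabicyclo[3.2.1]octane-2,3′-pyran]-3,6′-dione; 23 2-(tert-butyldimethylsilyloxy)-3-[(R)-1-(benzyloxy)propan-2-yl]buta-1,3-diene
Product: 24 Diels–Alder adduct: ring C as its C4=C5 tert-butyldimethylsilyl enol ether, cis-fused at C7–C8 to the spiro lactone, C3 as benzyl ether
Conditions: Et2AlCl (2.2 equiv), 23 (2 equiv), CH2Cl2, −78 → −20 °C; aq. NaHCO3/Rochelle salt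
Reagents that add atoms: none
Why: This is a Diels–Alder reaction, a concerted but asynchronous [4+2] cycloaddition between the HOMO of the 2-silyloxy diene and the LUMO of the unsaturated lactone, lowered by coordination of Et2AlCl to the C10 carbonyl; the closest known reaction type is the Lewis-acid-promoted addition of 2-silyloxy-1,3-dienes to 5,6-dihydropyran-2-ones and 4,4-disubstituted cyclohexenones. Ring C is closed in one suprafacial [4+2] event that forms C6–C7 and C8–C9 and leaves the C4=C5 silyl enol ether. The largest HOMO coefficient lies on C6 (the enol ether terminus) and the largest LUMO coefficient on the β-carbon C7, so C6 should bond to C7 and C9 to C8, which puts the side-chain carbon C4 next to C9. C8 follows from C7 because the cis geometry of the dienophile is retained, giving the cis ring fusion. C7 is set by the spiro centre C13: the branched C19, with C18 and the C20 methyl groups behind it, shields one face of C7=C8 while the flat C14 carbonyl leaves the other open, so the diene should add anti to C19. No endo/exo question arises because the diene has no terminal substituent, and C2 is too remote to matter. The step needs reactivity at a neopentyl β-carbon, met by Lewis-acid activation and an excess of electron-rich diene, and survival of the β-alkoxy ketone and the silyl enol ether, met by low temperature and a basic work-up.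

Step 17
Reactants: 24 Diels–Alder adduct (C4=C5 silyl enol ether)
Product: 26 C5 ketone with the side chain on C4 equatorial (trans to C10), via C4-epimeric ketone 25 (not isolated)
Conditions: 1 M HCl, THF, rt
Reagents that add atoms: none
Why: Hydrolysis of the silyl enol ether gives the C5 ketone, and acid-catalysed enolisation towards C4 should move the side chain into the equatorial position, trans to C10 with C13 equatorial on ring C, which is the target configuration. The lactone α-centre C8 enolises far more slowly than the ketone, so the cis ring fusion is kept.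

Step 18
Reactants: 26 C5 ketone
Product: 27 C5 p-toluenesulfonylhydrazone of 26
Conditions: TsNHNH2 (1.05 equiv), MeOH/THF, rt
Reagents that add atoms: p-toluenesulfonyl hydrazide, Cc1ccc(cc1)S(=O)(=O)NN
Why: Condensation is expected only at the C5 carbonyl, because the C14 carbonyl lies between the quaternary spiro centre C13 and the bicyclic bridge and is much more hindered.

Step 19
Reactants: 27 C5 p-toluenesulfonylhydrazone
Product: 29 benzyl ether of the C5-deoxygenated tricycle (C5 = CH2), via N-boryl hydrazine 28 (not isolated)
Conditions: catecholborane, CHCl3, 0 °C; NaOAc·3H2O, reflux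
Reagents that add atoms: none
Why: Kabalka variant of the Caglioti reduction: hydroboration of the C=N bond, then acetate-induced loss of sulfinate and extrusion of nitrogen from the diazene, should give the C5 methylene. The near-neutral conditions leave the lactone, the hindered ketone and the C4 and C8 stereocentres untouched.

Step 20
Reactants: 29 benzyl ether of the C5-deoxygenated tricycle
Product: 30 primary alcohol (C3–OH)
Conditions: H2 (1 atm), Pd/C, EtOAc, rt
Reagents that add atoms: none
Why: Hydrogenolysis of the benzyl ether; no alkene or other reducible group remains in the molecule.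

Step 21
Reactants: 30 primary alcohol (C3–OH)
Product: 32 target acid CNP0152427.2 (C2 R; C4 R; C7 R; C8 S; C13 S; C16 R; C19 R), via aldehyde 31 (not isolated)
Conditions: TEMPO (cat.), PhI(OAc)2 (2.2 equiv), MeCN/H2O (1:1), rt
Reagents that add atoms: water, O
Why: Oxoammonium-mediated oxidation to the aldehyde and, through its hydrate, to the acid proceeds under near-neutral conditions. These should not epimerise C2, open the lactone or disturb the β-alkoxy ketone.

## Compound list

1 | 4,4-dimethylcyclohex-2-en-1-one | CC1(C)CCC(=O)C=C1 | starting material
2 | 4,4-dimethylcyclohexa-2,5-dien-1-one | CC1(C)C=CC(=O)C=C1 | intermediate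
3 | (R)-5-ethenyl-4,4-dimethylcyclohex-2-en-1-one | C=C[C@H]1CC(=O)C=CC1(C)C | intermediate
4 | (5S,6R)-5-ethenyl-6-(hydroxymethyl)-4,4-dimethylcyclohex-2-en-1-one (as lithium alkoxide) | OC[C@@H]1C(=O)C=CC(C)(C)[C@H]1C=C | intermediate (not isolated)
5 | (5S,6R)-5-ethenyl-4,4-dimethyl-6-[(triisopropylsilyloxy)methyl]cyclohex-2-en-1-one | CC(C)[Si](C(C)C)(C(C)C)OC[C@@H]1C(=O)C=CC(C)(C)[C@H]1C=C | intermediate
6 | 5-ethenyl-6-(hydroxymethyl)-4,4-dimethyl-6-[(triisopropylsilyloxy)methyl]cyclohex-2-en-1-one, CH2OH trans and CH2OSi cis to ethenyl (as lithium alkoxide) | CC(C)[Si](C(C)C)(C(C)C)OC[C@@]1(CO)C(=O)C=CC(C)(C)[C@H]1C=C | intermediate (not isolated)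
7 | [6-ethenyl-5,5-dimethyl-2-oxo-1-[(triisopropylsilyloxy)methyl]cyclohex-3-en-1-yl]methyl acetate, CH2OAc trans to ethenyl | CC(C)[Si](C(C)C)(C(C)C)OC[C@@]1(COC(C)=O)C(=O)C=CC(C)(C)[C@H]1C=C | intermediate
8 | [6-formyl-5,5-dimethyl-2-oxo-1-[(triisopropylsilyloxy)methyl]cyclohex-3-en-1-yl]methyl acetate, CH2OAc trans to formyl | CC(C)[Si](C(C)C)(C(C)C)OC[C@@]1(COC(C)=O)C(=O)C=CC(C)(C)[C@H]1C=O | intermediate
9 | [6-(hydroxymethyl)-5,5-dimethyl-2-oxo-1-[(triisopropylsilyloxy)methyl]cyclohex-3-en-1-yl]methyl acetate | CC(C)[Si](C(C)C)(C(C)C)OC[C@@]1(COC(C)=O)C(=O)C=CC(C)(C)[C@H]1CO | intermediate (not isolated)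
10 | [8,8-dimethyl-3-oxo-2-[(triisopropylsilyloxy)methyl]-6-oxabicyclo[3.2.1]octan-2-yl]methyl acetate, CH2OAc exo | CC(C)[Si](C(C)C)(C(C)C)OC[C@@]2(COC(C)=O)C(=O)C[C@H]3OC[C@@H]2C3(C)C | intermediate (not isolated)
11 | 2-(hydroxymethyl)-8,8-dimethyl-2-[(triisopropylsilyloxy)methyl]-6-oxabicyclo[3.2.1]octan-3-one, CH2OH exo, CH2OSi endo | CC(C)[Si](C(C)C)(C(C)C)OC[C@@]2(CO)C(=O)C[C@H]3OC[C@@H]2C3(C)C | intermediate
12 | 8,8-dimethyl-3-oxo-2-[(triisopropylsilyloxy)methyl]-6-oxabicyclo[3.2.1]octane-2-carbaldehyde, CHO exo | CC(C)[Si](C(C)C)(C(C)C)OC[C@@]2(C=O)C(=O)C[C@H]3OC[C@@H]2C3(C)C | intermediate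
13 | methyl bis(2,2,2-trifluoroethyl)phosphonoacetate | COC(=O)CP(=O)(OCC(F)(F)F)OCC(F)(F)F | starting material
14 | methyl (Z)-3-[8,8-dimethyl-3-oxo-2-[(triisopropylsilyloxy)methyl]-6-oxabicyclo[3.2.1]octan-2-yl]prop-2-enoate, alkenyl exo | CC(C)[Si](C(C)C)(C(C)C)OC[C@@]2(/C=C\C(=O)OC)C(=O)C[C@H]3OC[C@@H]2C3(C)C | intermediate
15 | methyl (Z)-3-[2-(hydroxymethyl)-8,8-dimethyl-3-oxo-6-oxabicyclo[3.2.1]octan-2-yl]prop-2-enoate | OC[C@@]2(/C=C\C(=O)OC)C(=O)C[C@H]3OC[C@@H]2C3(C)C | intermediate (not isolated)
16 | 8,8-dimethyl-2′H-spiro[6-oxabicyclo[3.2.1]octane-2,3′-pyran]-3,6′-dione (C13 S, C16 R, C19 R) | O=C1OC[C@@]2(C=C1)C(=O)C[C@H]3OC[C@@H]2C3(C)C | intermediate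
17 | methyl (S)-3-hydroxy-2-methylpropanoate | C[C@@H](CO)C(=O)OC | starting material
18 | methyl (S)-3-(benzyloxy)-2-methylpropanoate | C[C@@H](COCc1ccccc1)C(=O)OC | intermediate
19 | (S)-3-(benzyloxy)-N-methoxy-N,2-dimethylpropanamide | C[C@@H](COCc1ccccc1)C(=O)N(C)OC | intermediate
20 | (S)-5-(benzyloxy)-2-ethoxy-4-methylpent-1-en-3-one | C[C@@H](COCc1ccccc1)C(=O)C(=C)OCC | intermediate
21 | (R)-{[(4-ethoxy-2-methyl-3-methylidenepent-4-en-1-yl)oxy]methyl}benzene | C[C@@H](COCc1ccccc1)C(=C)C(=C)OCC | intermediate
22 | (R)-5-(benzyloxy)-4-methyl-3-methylidenepentan-2-one | C[C@@H](COCc1ccccc1)C(=C)C(C)=O | intermediate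
23 | 2-(tert-butyldimethylsilyloxy)-3-[(R)-1-(benzyloxy)propan-2-yl]buta-1,3-diene | C[C@@H](COCc1ccccc1)C(=C)C(=C)O[Si](C)(C)C(C)(C)C | intermediate
24 | Diels–Alder adduct, ring C C4=C5 silyl enol ether, cis-fused spiro lactone, C3 benzyl ether | C[C@@H](COCc1ccccc1)C1=C(O[Si](C)(C)C(C)(C)C)C[C@@H]2[C@H](C1)C(=O)OC[C@]21C(=O)C[C@H]2OC[C@@H]1C2(C)C | intermediate
25 | C5 ketone, C4 epimer (side chain cis to C10) | C[C@@H](COCc1ccccc1)[C@H]1C(=O)C[C@@H]2[C@H](C1)C(=O)OC[C@]21C(=O)C[C@H]2OC[C@@H]1C2(C)C | intermediate (not isolated)
26 | C5 ketone, side chain on C4 equatorial and trans to C10 | C[C@@H](COCc1ccccc1)[C@@H]1C(=O)C[C@@H]2[C@H](C1)C(=O)OC[C@]21C(=O)C[C@H]2OC[C@@H]1C2(C)C | intermediate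
27 | C5 p-toluenesulfonylhydrazone of 26 | C[C@@H](COCc1ccccc1)[C@@H]1C(=NNS(=O)(=O)c3ccc(C)cc3)C[C@@H]2[C@H](C1)C(=O)OC[C@]21C(=O)C[C@H]2OC[C@@H]1C2(C)C | intermediate
28 | N-(1,3,2-benzodioxaborol-2-yl) tosylhydrazine at C5 | C[C@@H](COCc1ccccc1)[C@@H]1C(N(NS(=O)(=O)c3ccc(C)cc3)B3Oc4ccccc4O3)C[C@@H]2[C@H](C1)C(=O)OC[C@]21C(=O)C[C@H]2OC[C@@H]1C2(C)C | intermediate (not isolated)
29 | C5-deoxygenated tricycle, C3 benzyl ether | C[C@@H](COCc1ccccc1)[C@@H]1CC[C@@H]2[C@H](C1)C(=O)OC[C@]21C(=O)C[C@H]2OC[C@@H]1C2(C)C | intermediate
30 | C3 primary alcohol | C[C@@H](CO)[C@@H]1CC[C@@H]2[C@H](C1)C(=O)OC[C@]21C(=O)C[C@H]2OC[C@@H]1C2(C)C | intermediate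
31 | C3 aldehyde | C[C@@H](C=O)[C@@H]1CC[C@@H]2[C@H](C1)C(=O)OC[C@]21C(=O)C[C@H]2OC[C@@H]1C2(C)C | intermediate (not isolated)
32 | CNP0152427.2, (2R)-propanoic acid on C4 of ring C (C2 R, C4 R, C7 R, C8 S, C13 S, C16 R, C19 R) | C[C@@H](C(=O)O)[C@@H]1CC[C@@H]2[C@H](C1)C(=O)OC[C@]21C(=O)C[C@H]2OC[C@@H]1C2(C)C | target

## Step count and least certain steps

Total step count: 21. Longest linear sequence: 15 steps (steps 1 to 9, then 16 to 21); the diene branch (steps 10 to 15) is 6 steps.

Step 16 (key step). What may go wrong:
- sluggish cycloaddition at the neopentyl β-carbon C7, so that the diene is desilylated or polymerised before it reacts;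
- addition to the wrong face if aluminium bound to the C14 carbonyl makes that side the more crowded one;
- Lewis-acid-induced opening of the ether bridge.

Fallback: an anionic double Michael sequence that sets out from 16 and 22. The lithium dienolate of 22 (LiN(i-Pr)2, THF, −78 °C) should add through C6 to C7 of 16 without any Lewis acid. The lactone enolate then closes onto C9 of the regenerated enone (6-endo-trig), and protonation and the acid treatment of step 17 give 26. If the second addition stalls, the open-chain Michael adduct F1 is isolated and closed with catalytic KOt-Bu. The fallback returns to the route at 26.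

Step 2. What may go wrong: a second vinyl addition to the remaining enone of 3, slow transmetalation, or low enantioselectivity at a β-carbon next to the quaternary C20. Fallback: from 1, the same type of rhodium-catalysed addition is run on the simple enone, where precedent is closest and over-addition is impossible, to give (R)-3-ethenyl-4,4-dimethylcyclohexan-1-one F2. Kinetic enolisation away from the substituted side (LiN(i-Pr)2, Me3SiCl, −78 °C) gives the silyl enol ether F3, and Saegusa–Ito oxidation (Pd(OAc)2, MeCN) introduces C15=C16. The fallback returns at 3.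

Step 4. What may go wrong: incomplete deprotonation of the hindered C13–H, β-elimination of silyloxide from the lithium enolate (loss of C12), or erosion of facial selectivity. Fallback: from 5, soft enolisation (Me3SiOTf, Et3N) gives the bis-silyl dienol ether F4 without a free enolate. A Mukaiyama aldol reaction with aqueous formaldehyde catalysed by Sc(OTf)3 gives 6, which is isolated and acetylated (Ac2O, pyridine, DMAP). The fallback returns at 7.

Step 6. What may go wrong: over-reduction of the enone carbonyl, early loss of the acetate so that the C7 oxygen competes for C16, or retro-aldol loss of C7 from the free alkoxide under base. Fallback: from 5, the aldolate of step 4 is trapped with Et3SiCl instead of Ac2O to give the bis-silyl ether F5. Lemieux–Johnson cleavage gives the aldehyde F6, and NaBH4 then DBU gives the bicyclic triethylsilyl ether F7. The primary triethylsilyl ether is then oxidised directly under Swern conditions ((COCl)2, DMSO; Et3N), so a free C7 alkoxide is never exposed to base. The fallback returns at 12.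

Step 18. What may go wrong: competing condensation at the C14 carbonyl, or slow condensation at C5 because of the branched C4 substituent. Fallback: from 26, LiBH(s-Bu)3 at −78 °C should reduce only the less hindered C5 carbonyl to the alcohol F8. 1,1′-Thiocarbonyldiimidazole gives the imidazole-1-carbothioate F9, and Barton–McCombie reduction (Bu3SnH, AIBN, toluene, reflux) removes the oxygen. The fallback returns at 29.

## Further compounds

F1 | step 16 | Michael adduct: C6–C7 bond formed, C5 ketone with C4=C9 enone, saturated lactone | C[C@@H](COCc1ccccc1)C(=C)C(=O)C[C@@H]1CC(=O)OC[C@]12C(=O)C[C@H]3OC[C@@H]2C3(C)C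
F2 | step 2 | (R)-3-ethenyl-4,4-dimethylcyclohexan-1-one | C=C[C@H]1CC(=O)CCC1(C)C
F3 | step 2 | (R)-[(5-ethenyl-4,4-dimethylcyclohex-1-en-1-yl)oxy]trimethylsilane | C=C[C@H]1CC(O[Si](C)(C)C)=CCC1(C)C
F4 | step 4 | bis-silyl dienol ether of 5 (C13=C14 trimethylsilyl enol ether) | CC(C)[Si](C(C)C)(C(C)C)OCC1=C(O[Si](C)(C)C)C=CC(C)(C)[C@H]1C=C
F5 | step 6 | 5-ethenyl-4,4-dimethyl-6-[(triethylsilyloxy)methyl]-6-[(triisopropylsilyloxy)methyl]cyclohex-2-en-1-one, CH2OSiEt3 trans to ethenyl | CC(C)[Si](C(C)C)(C(C)C)OC[C@@]1(CO[Si](CC)(CC)CC)C(=O)C=CC(C)(C)[C@H]1C=C
F6 | step 6 | C18 aldehyde of F5 | CC(C)[Si](C(C)C)(C(C)C)OC[C@@]1(CO[Si](CC)(CC)CC)C(=O)C=CC(C)(C)[C@H]1C=O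
F7 | step 6 | 8,8-dimethyl-2-[(triethylsilyloxy)methyl]-2-[(triisopropylsilyloxy)methyl]-6-oxabicyclo[3.2.1]octan-3-one, CH2OSiEt3 exo | CC(C)[Si](C(C)C)(C(C)C)OC[C@@]2(CO[Si](CC)(CC)CC)C(=O)C[C@H]3OC[C@@H]2C3(C)C
F8 | step 18 | C5 alcohol of 26 (C5 configuration not defined) | C[C@@H](COCc1ccccc1)[C@@H]1C(O)C[C@@H]2[C@H](C1)C(=O)OC[C@]21C(=O)C[C@H]2OC[C@@H]1C2(C)C
F9 | step 18 | O-(C5) 1H-imidazole-1-carbothioate of F8 | C[C@@H](COCc1ccccc1)[C@@H]1C(OC(=S)n3ccnc3)C[C@@H]2[C@H](C1)C(=O)OC[C@]21C(=O)C[C@H]2OC[C@@H]1C2(C)C
A1 | alternative 1 | ring A enone (C13=C19) bearing ring C on C13 and an oxyacetic acid on the C16 oxygen | C[C@@H](C(=O)OC(C)(C)C)[C@@H]1CC[C@@H](C2=CC(C)(C)[C@H](OCC(=O)O)CC2=O)[C@H](C1)C(=O)OC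
A2 | alternative 1 | bridged ketone with C13–H, C10 methyl ester and C3 tert-butyl ester | C[C@@H](C(=O)OC(C)(C)C)[C@@H]1CC[C@@H]([C@H]2C(=O)C[C@H]3OC[C@@H]2C3(C)C)[C@H](C1)C(=O)OC
A3 | alternative 2 | geranyl acetate | CC(=O)OC/C=C(\C)CCC=C(C)C
A4 | alternative 2 | (6R)-6,7-epoxygeranyl acetate | CC(=O)OC/C=C(\C)CC[C@H]1OC1(C)C
A5 | alternative 2 | cis-(3-hydroxy-2,2-dimethyl-6-methylenecyclohexyl)methyl acetate | C=C1CC[C@@H](O)C(C)(C)[C@H]1COC(C)=O
A6 | alternative 3 | 2-methoxy-3,3-dimethyl-4-[2-(trimethylsilylmethyl)prop-2-en-1-yl]tetrahydrofuran (acetal carbon as anomer mixture) | COC1OC[C@@H](CC(=C)C[Si](C)(C)C)C1(C)C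
A7 | alternative 3 | 8,8-dimethyl-3-methylene-6-oxabicyclo[3.2.1]octane | C=C1C[C@H]2OC[C@@H](C1)C2(C)C
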